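## Retrosynthetic overview
1. The C6–quaternary carbon bond is made last, by a [3,3] O→C shift of a prenyl group from O5. C6 is the only open ortho site, so the regiochemistry is fixed.
2. Ring C (O1–C2) and the C3–OH trace back to a 2'-hydroxychalcone. A catalyst-controlled 6-endo oxa-Michael closure (chalcone isomerase mode) sets C2. A C3 oxygenation anti to the aryl group (flavanone 3-hydroxylase mode) follows in the same telescoped operation.
3. The chalcone comes from a Claisen–Schmidt union of a ring A acetophenone and a ring B benzaldehyde.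
4. The 6'-O-prenyl ether leaves a single phenol free for ring closure, pushes the chalcone/flavanone equilibrium to the closed form, and carries the C5 unit.
5. Ring order: rings A and B are bought (phloroacetophenone, vanillin). Ring C is the only ring formed.

Assumption 1: the quinidine-derived thiourea is taken to give the 2S flavanone. If the sense is opposite, the quinine-derived pseudoenantiomer is used and nothing else changes.
Assumption 2: the oxan-2-yl (THP) acetal carbons are stereorandom. They are left undefined in names and SMILES, and they disappear in step 5.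

## Route

Step 1
Reactants: 1 2,4,6-trihydroxyacetophenone (phloroacetophenone, dried)
Product: 2 1-[2,6-dihydroxy-4-(oxan-2-yloxy)phenyl]ethanone
Conditions: DHP (1.1 equiv), PPTS (5 mol %), THF–CH2Cl2, 0 °C → rt
Reagents that add atoms: 3,4-dihydro-2H-pyran (DHP), C1=COCCC1
Why: Acid-catalysed acetalisation (THP ether formation) works here because the 4-OH is the least hindered hydroxyl and the only one never tied up in the hydrogen bond to the acetyl carbonyl, so it adds first with a near-stoichiometric charge of DHP.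

Step 2
Reactants: 2 1-[2,6-dihydroxy-4-(oxan-2-yloxy)phenyl]ethanone; 3 prenyl bromide (1-bromo-3-methylbut-2-ene)
Product: 4 1-[2-hydroxy-6-(3-methylbut-2-enyloxy)-4-(oxan-2-yloxy)phenyl]ethanone
Conditions: K2CO3 (1.5 equiv), acetone, reflux
Reagents that add atoms: none
Why: In this Williamson ether synthesis the two remaining hydroxyls are equivalent, and after the first O-alkylation the last one is locked in a strong chelate to the carbonyl, so the reaction stops at the mono-ether.

Step 3
Reactants: 5 vanillin
Product: 6 3-methoxy-4-(oxan-2-yloxy)benzaldehyde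
Conditions: DHP (1.5 equiv), PPTS (5 mol %), CH2Cl2, rt
Reagents that add atoms: 3,4-dihydro-2H-pyran (DHP), C1=COCCC1
Why: THP ether formation masks the para-phenol, whose phenoxide would otherwise deactivate the aldehyde in step 4 and open a quinone-methide racemisation path in step 5.

Step 4
Reactants: 4 1-[2-hydroxy-6-(3-methylbut-2-enyloxy)-4-(oxan-2-yloxy)phenyl]ethanone; 6 3-methoxy-4-(oxan-2-yloxy)benzaldehyde
Product: 7 (E)-1-[2-hydroxy-6-(3-methylbut-2-enyloxy)-4-(oxan-2-yloxy)phenyl]-3-[3-methoxy-4-(oxan-2-yloxy)phenyl]prop-2-en-1-one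
Conditions: KOH (50% aq), EtOH, rt, 36 h; cold aq citric acid to pH 6
Reagents that add atoms: none
Why: The Claisen–Schmidt condensation (aldol, then E1cB loss of water) gives the thermodynamic E-enone, the acetals and the allylic ether are base-stable, and in strong base the product rests as the ring-open phenoxide so no racemic flavanone forms before the asymmetric step.

Step 5
Reactants: 7 (E)-chalcone
Product: 11 (2R,3R)-3,7-dihydroxy-2-(4-hydroxy-3-methoxyphenyl)-5-(3-methylbut-2-enyloxy)-2,3-dihydrochromen-4-one, via (2S)-flavanone 8 (not isolated), via silyl enol ether 9 (not isolated), via silyloxy-oxirane 10 (not isolated)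
Conditions: a) 1-[3,5-bis(trifluoromethyl)phenyl]-3-[(9R)-6'-methoxycinchonan-9-yl]thiourea (10 mol %), PhMe, 0 °C, 48 h, short SiO2 pad; b) TMSOTf (1.1 equiv), Et3N (2 equiv), CH2Cl2, −20 °C, pentane, decant from the ammonium salt, concentrate cold in the dark; c) DMDO (1.05 equiv), acetone–CH2Cl2, −78 → −40 °C; d) PPTS (20 mol %), MeOH, rt
Reagents that add atoms: dimethyldioxirane (DMDO), CC1(C)OO1; trimethylsilyl trifluoromethanesulfonate (TMSOTf), C[Si](C)(C)OS(=O)(=O)C(F)(F)F (its silyl group is carried by 9 and 10 only)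
Why: Proposed new method: the closest known reaction types are the cinchona-thiourea-catalysed enantioselective intramolecular oxa-Michael cyclisation of 2'-hydroxychalcones (most reliable when an extra alpha-ester activates the enone) and the Rubottom oxidation, and the new element is to cyclise the unactivated chalcone and freeze the labile C2 centre at once: the quinuclidine nitrogen takes the 2'-OH proton while the thiourea hydrogen-bonds the carbonyl, so the only free phenoxide adds 6-endo to one face of the E-enone and sets C2 (S), the 6'-prenyloxy group twists the aryl ketone out of conjugation, which drives the equilibrium to the flavanone and slows the retro-addition that erodes ee, soft enolisation avoids the free enolate that would ring-open by E1cB, DMDO attacks the electron-rich enol ether (far faster than the inductively deactivated prenyl ether alkene) anti to the 2-aryl group and sets C3 (R, 2,3-trans), and mild methanolysis collapses the oxirane to the ketol and removes TMS and both THP groups without touching the aryl prenyl ether.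

Step 6
Reactants: 11 (2R,3R)-5-O-prenyl dihydroflavonol
Product: 13 (2R,3R)-3,5,7-trihydroxy-2-(4-hydroxy-3-methoxyphenyl)-6-(2-methylbut-3-en-2-yl)-2,3-dihydrochromen-4-one, via ortho-dienone 12 (not isolated)
Conditions: Eu(fod)3 (10 mol %; fod = 6,6,7,7,8,8,8-heptafluoro-2,2-dimethyloctane-3,5-dionate), CHCl3, sealed tube, 70 °C, Ar, dark
Reagents that add atoms: none
Why: In this aromatic Claisen rearrangement, oxophilic trivalent europium chelated by the C4 carbonyl and O5 polarises the O–CH2 bond, the [3,3] shift can only reach C6 because the other ortho carbon C4a is quaternary, the free 7-OH makes dienone 12 a vinylogous acid that tautomerises faster than it can undergo Cope migration to C8, and no stereocentre is touched (any C2 epimer formed by ring opening reverts to the more stable trans isomer because C3 stays fixed).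

## Compound list
1 | 2,4,6-trihydroxyacetophenone | CC(=O)c1c(O)cc(O)cc1O | starting material
2 | 1-[2,6-dihydroxy-4-(oxan-2-yloxy)phenyl]ethanone (acetal carbon racemic) | CC(=O)c1c(O)cc(OC2CCCCO2)cc1O | intermediate
3 | prenyl bromide, 1-bromo-3-methylbut-2-ene | CC(C)=CCBr | starting material
4 | 1-[2-hydroxy-6-(3-methylbut-2-enyloxy)-4-(oxan-2-yloxy)phenyl]ethanone | CC(=O)c1c(O)cc(OC2CCCCO2)cc1OCC=C(C)C | intermediate
5 | vanillin | COc1cc(C=O)ccc1O | starting material
6 | 3-methoxy-4-(oxan-2-yloxy)benzaldehyde | COc1cc(C=O)ccc1OC1CCCCO1 | intermediate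
7 | (E)-2'-hydroxy-6'-prenyloxy-4,4'-bis(oxan-2-yloxy)-3-methoxychalcone | O=C(/C=C/c1ccc(OC2CCCCO2)c(OC)c1)c1c(O)cc(OC2CCCCO2)cc1OCC=C(C)C | intermediate
8 | (2S)-2-[3-methoxy-4-(oxan-2-yloxy)phenyl]-5-(3-methylbut-2-enyloxy)-7-(oxan-2-yloxy)-2,3-dihydrochromen-4-one (not isolated) | CC(C)=CCOc1cc(OC2CCCCO2)cc2c1C(=O)C[C@@H](c1ccc(OC3CCCCO3)c(OC)c1)O2 | intermediate
9 | (2S)-4-trimethylsilyloxy-2H-chromene derived from 8 (not isolated) | CC(C)=CCOc1cc(OC2CCCCO2)cc2c1C(O[Si](C)(C)C)=C[C@@H](c1ccc(OC3CCCCO3)c(OC)c1)O2 | intermediate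
10 | 3,4-epoxide of 9, 4-OTMS retained, oxirane oxygen trans to the 2-aryl group (not isolated) | CC(C)=CCOc1cc(OC2CCCCO2)cc2c1[C@]3(O[Si](C)(C)C)O[C@@H]3[C@@H](c1ccc(OC4CCCCO4)c(OC)c1)O2 | intermediate
11 | (2R,3R)-3,7-dihydroxy-2-(4-hydroxy-3-methoxyphenyl)-5-(3-methylbut-2-enyloxy)-2,3-dihydrochromen-4-one | CC(C)=CCOc1cc(O)cc2c1C(=O)[C@H](O)[C@@H](c1ccc(O)c(OC)c1)O2 | intermediate
12 | ortho-dienone: C5 ketone, sp3 C6 bearing H and 2-methylbut-3-en-2-yl (C6 undefined), C7 enol, (2R,3R) retained (not isolated) | C=CC(C)(C)C1C(O)=CC2=C(C1=O)C(=O)[C@H](O)[C@@H](c1ccc(O)c(OC)c1)O2 | intermediate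
13 | (2R,3R)-3,5,7-trihydroxy-2-(4-hydroxy-3-methoxyphenyl)-6-(2-methylbut-3-en-2-yl)-2,3-dihydrochromen-4-one | C=CC(C)(C)c1c(O)cc2c(c1O)C(=O)[C@H](O)[C@@H](c1ccc(O)c(OC)c1)O2 | target

## Count and risks
Total steps: 6. Step 5 is one telescoped four-stage operation in which 8, 9 and 10 are not isolated.
Longest linear sequence: 5 steps (1 → 2 → 4 → 7 → 11 → 13).
The ee is read on 11 by chiral HPLC and can be raised by recrystallising 11 or 13.

**Most likely to fail, first: step 5.**
- The electron-rich, unactivated chalcone may cyclise slowly or with modest ee.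
- The 2H-chromene 9 may lose configuration by electrocyclic opening if it is warmed or exposed to light.
- DMDO may touch the prenyl ether alkene.

The fallback sets out from 7 and comes back at 11. It gives up catalyst control of the C–O bond formation and installs both stereocentres as an epoxide. Compound 7 is O-silylated (NaH, TIPSCl, THF, 0 °C) to the 2'-O-triisopropylsilyl chalcone F1. Juliá–Colonna epoxidation (poly-L-leucine, urea–H2O2, DBU, THF) gives the (alphaR,betaS)-epoxychalcone F2, and the nucleophilic peroxide ignores the prenyl alkene. TBAF/AcOH frees the 2'-hydroxy epoxychalcone F3. PPTS in CH2Cl2 then triggers 6-endo opening at the p-alkoxybenzylic carbon with inversion, giving the bis-THP trans-dihydroflavonol F4. Adding MeOH to the same flask strips the acetals and delivers 11.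

**Second: step 6.**
- The 3-OH/4-C=O ketol may bind the europium unproductively.
- The prenyl ether may simply be cleaved.
- Some dienone 12 may escape by Cope shift to the 8-prenyl isomer.

The fallback sets out from 8 and comes back at 13. It moves the prenyl shift ahead of the hydroxylation, so the rearrangement runs on a 3-deoxy flavanone and the oxidant later meets only an inert vinyl group. Compound 8 is collected after the silica pad and treated with PPTS/MeOH to give (2S)-5-O-prenylhomoeriodictyol F5. Eu(fod)3 in CHCl3 at 70 °C takes it through the ortho-dienone F6 to (2S)-6-(2-methylbut-3-en-2-yl)homoeriodictyol F7. Excess TMSOTf/Et3N gives the tetrakis(trimethylsilyl) enol ether F8. DMDO at −78 °C gives the silyloxy-oxirane F9 anti to the aryl group, and PPTS/MeOH releases 13. The price is a C2 centre that has no C3 anchor during the heating.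

**Third: step 1.**
- In 1 the two ortho hydroxyls share one carbonyl, so the 4-O selectivity is only moderate.
- The nucleophilic ring may be C-alkylated by the oxocarbenium ion.

The fallback sets out from 1 and comes back at 4. It reverses the order of events, so the acetal is put on when only one unchelated hydroxyl is left. TBSCl/imidazole (DMF, 0 °C) gives the 4-O-tert-butyldimethylsilyl ether F10. A Mitsunobu reaction with 3-methylbut-2-en-1-ol (PPh3, DIAD, THF) gives the 6-O-prenyl silyl ether F11. TBAF/AcOH gives 2,4-dihydroxy-6-prenyloxyacetophenone F12. DHP/PPTS then reacts only at the 4-OH and gives 4.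

## Further compounds
F1 | step 5 | (E)-2'-O-triisopropylsilyl ether of chalcone 7 | O=C(/C=C/c1ccc(OC2CCCCO2)c(OC)c1)c1c(O[Si](C(C)C)(C(C)C)C(C)C)cc(OC2CCCCO2)cc1OCC=C(C)C
F2 | step 5 | (2R,3S)-oxirane (alphaR,betaS) of F1 | O=C([C@@H]1O[C@H]1c1ccc(OC2CCCCO2)c(OC)c1)c1c(O[Si](C(C)C)(C(C)C)C(C)C)cc(OC2CCCCO2)cc1OCC=C(C)C
F3 | step 5 | 2'-hydroxy (alphaR,betaS)-epoxychalcone | O=C([C@@H]1O[C@H]1c1ccc(OC2CCCCO2)c(OC)c1)c1c(O)cc(OC2CCCCO2)cc1OCC=C(C)C
F4 | step 5 | (2R,3R)-3-hydroxy-5-prenyloxy-7,4'-bis(oxan-2-yloxy)-3'-methoxyflavanone | CC(C)=CCOc1cc(OC2CCCCO2)cc2c1C(=O)[C@H](O)[C@@H](c1ccc(OC3CCCCO3)c(OC)c1)O2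
F5 | step 6 | (2S)-5-O-prenylhomoeriodictyol | CC(C)=CCOc1cc(O)cc2c1C(=O)C[C@@H](c1ccc(O)c(OC)c1)O2
F6 | step 6 | ortho-dienone from F5 (C6 undefined) | C=CC(C)(C)C1C(O)=CC2=C(C1=O)C(=O)C[C@@H](c1ccc(O)c(OC)c1)O2
F7 | step 6 | (2S)-6-(2-methylbut-3-en-2-yl)homoeriodictyol | C=CC(C)(C)c1c(O)cc2c(c1O)C(=O)C[C@@H](c1ccc(O)c(OC)c1)O2
F8 | step 6 | (2S)-4,5,7,4'-tetrakis(trimethylsilyloxy)-2H-chromene from F7 | C=CC(C)(C)c1c(O[Si](C)(C)C)cc2c(c1O[Si](C)(C)C)C(O[Si](C)(C)C)=C[C@@H](c1ccc(O[Si](C)(C)C)c(OC)c1)O2
F9 | step 6 | 3,4-epoxide of F8, oxirane oxygen trans to the 2-aryl group | C=CC(C)(C)c1c(O[Si](C)(C)C)cc2c(c1O[Si](C)(C)C)[C@]3(O[Si](C)(C)C)O[C@@H]3[C@@H](c1ccc(O[Si](C)(C)C)c(OC)c1)O2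
F10 | step 1 | 1-[4-(tert-butyldimethylsilyloxy)-2,6-dihydroxyphenyl]ethanone | CC(=O)c1c(O)cc(O[Si](C)(C)C(C)(C)C)cc1O
F11 | step 1 | 1-[4-(tert-butyldimethylsilyloxy)-2-hydroxy-6-(3-methylbut-2-enyloxy)phenyl]ethanone | CC(=O)c1c(O)cc(O[Si](C)(C)C(C)(C)C)cc1OCC=C(C)C
F12 | step 1 | 1-[2,4-dihydroxy-6-(3-methylbut-2-enyloxy)phenyl]ethanone | CC(=O)c1c(O)cc(O)cc1OCC=C(C)C
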